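Numbering follows the prostanoid skeleton (C1 = ester carbon, ring C8–C12, C20 = chain end). Retrosynthesis: first the C12 silyl ether, then C6–C7 (Suzuki coupling of a C1–C6 (E)-alkenylboronate with a (Z)-enol triflate at C7), then C7 (C-formylation of C8), and last the ring, cut at C9–C10 and C11–C12 at once.
Enabling feature: ring C8–C12 is a cyclopent-2-enone whose C9 carbonyl lies between C10(Cl)=C11 and C8, and whose C12 bears oxygen but no hydrogen. It is the Nazarov product of the pentadienyl cation C11=C10–C9(O)–C8=C12, in which two acceptor carbons (C11, C12; like polarity) are joined by electrocyclisation.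
Precursor: a 1-chlorovinyl anion (C10–C11, from vinyl chloride) and the morpholine amide of a 3-silyloxy-enoic acid (C9–C8=C12, from (3Z)-non-3-enoic acid and Meldrum's acid). The silyl group masks the 1,3-dicarbonyl unit for the event and then protects O12 until the last step.
Forward order: C12–C20 and C8–C9 are assembled first; one flask then forms C9–C10 (acylation) and C11–C12 (4π closure), which makes the only ring; C7 and C1–C6 follow, then desilylation.
Stereochemistry: C12 from the sense of conrotation inside a chiral ion pair (both enol ether isomers converge); 7Z from a chelation-controlled (Z)-enol triflate and retentive coupling; 5E from syn-hydroboration; 14Z from the starting alcohol.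

Key step: step 4

Assumption: the chiral acid of step 4 is the N-triflyl phosphoramide of 3,3'-bis(2,4,6-triisopropylphenyl)-1,1'-bi-2-naphthol. Which of its enantiomers gives the (S) product of the key step cannot be predicted, so whichever proves to deliver it would be taken.

Step 1
Reactants: 1 (3Z)-non-3-en-1-ol
Product: 2 (3Z)-non-3-enoic acid
Conditions: CrO3, H2SO4, H2O, acetone, 0 °C
Reagents that add atoms: water, O
Why: Jones oxidation through the aldehyde hydrate should give the β,γ-unsaturated acid, and at 0 °C with short contact the skipped Z-alkene should neither move into conjugation nor isomerise; no stereocentre is formed.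

Step 2
Reactants: 2 (3Z)-non-3-enoic acid; 3 Meldrum's acid; 4 morpholine
Product: 6 (5Z)-1-(morpholin-4-yl)undec-5-ene-1,3-dione, via acyl Meldrum's acid 5 (not isolated)
Conditions: DCC, DMAP, CH2Cl2, 0 °C → rt; then 4, toluene, 80 °C
Reagents that add atoms: none
Why: Carbodiimide-mediated C-acylation of Meldrum's acid and thermal loss of acetone and CO2 to an acylketene that morpholine traps (the acyl-Meldrum's-acid route to β-keto amides) should deliver the 1,3-dicarbonyl unit C12–C8–C9 without a base strong enough to move the skipped alkene; no stereocentre is formed.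

Step 3
Reactants: 6 (5Z)-1-(morpholin-4-yl)undec-5-ene-1,3-dione
Product: 7 (2Z,5Z)-1-(morpholin-4-yl)-3-[(triethylsilyl)oxy]undeca-2,5-dien-1-one
Conditions: Et3SiOTf, Et3N, CH2Cl2, −78 → 0 °C
Reagents that add atoms: triethylsilyl trifluoromethanesulfonate, CC[Si](CC)(CC)OS(=O)(=O)C(F)(F)F
Why: Soft enolisation and O-silylation of the 1,3-dicarbonyl compound at the ketone oxygen (silyl enol ether formation) should give the conjugated enol ether, which removes the acidic C8–H2, makes C12 an oxygen-bearing vinyl terminus and installs the O12 protecting group; the 2Z isomer is expected from the chelated enol, but the geometry is not critical for step 4.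

Step 4
Reactants: 7 (2Z,5Z)-1-(morpholin-4-yl)-3-[(triethylsilyl)oxy]undeca-2,5-dien-1-one; 8 vinyl chloride
Product: 12 (4S)-2-chloro-4-[(2Z)-oct-2-en-1-yl]-4-[(triethylsilyl)oxy]cyclopent-2-en-1-one, via 1-chlorovinyllithium 9 (not isolated), via lithium hemiaminal alkoxide 10 (not isolated), via cross-conjugated dienone 11 (not isolated)
Conditions: s-BuLi, THF/Et2O/pentane, −110 °C; then 7, −100 → −78 °C; then N-triflyl phosphoramide acid (2.2 equiv, enantiomer giving 4S, recovered), CH2Cl2, −78 → 0 °C; aq. HCl
Reagents that add atoms: none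
Why: Proposed new method: 1-chlorovinyllithium 9 adds once to the amide carbonyl of 7 (C9–C10; conjugate attack is blocked at the fully substituted C12, and the lithium hemiaminal alkoxide 10 does not collapse until it is protonated), and the chiral acid then releases morpholine and the dienone 11, whose O-protonated form is the pentadienyl cation C11=C10–C9(OH)–C8=C12 that closes ring C8–C12 by a thermal 4π-conrotatory electrocyclisation (Nazarov cyclisation, C11–C12). The closest known reaction types are the one-flask cationic cyclopentannelation (organolithium addition to an α,β-unsaturated morpholine amide with Nazarov closure on acidic quench) and Nazarov cyclisations promoted by chiral N-triflyl phosphoramides; closure onto a heteroatom-bearing, fully substituted terminus is precedented for 3-acylbenzofurans, but a silyl enol ether terminus, a 1-chlorovinyl partner and the one-flask asymmetric form have not been shown. The new stereocentre C12 is set by the sense of conrotation within the ion pair of the cation and the chiral phosphoramide anion, which is the only anion in the flask, and because C8–C12 is a single bond in the oxocarbenium form of the cation, both enol ether isomers of 7 funnel into the same product. Termination is unambiguous: the 2-oxyallyl cation C10–C9–C8 can lose a proton only from C11 (C12 has none), which gives the C10=C11 enone with chlorine on C10 and C8 as CH2. The step needs ring closure to outrun transfer of the silyl group from the cation (which would free a 1,3-diketone), and this is favoured by the bulky triethylsilyl group, the weakly nucleophilic anion and the polarisation of the cation, in which the chlorine lone pair makes C11 the donor terminus and the silyloxy group makes C12 the acceptor terminus.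

Step 5
Reactants: 12 (4S)-2-chloro-4-[(2Z)-oct-2-en-1-yl]-4-[(triethylsilyl)oxy]cyclopent-2-en-1-one
Product: 13 (4R,5Z)-2-chloro-5-(hydroxymethylidene)-4-[(2Z)-oct-2-en-1-yl]-4-[(triethylsilyl)oxy]cyclopent-2-en-1-one
Conditions: LiN(SiMe3)2, THF, −78 °C; then CF3CH2OCHO, −78 °C; aq. NH4Cl
Reagents that add atoms: 2,2,2-trifluoroethyl formate, O=COCC(F)(F)F
Why: Claisen-type C-formylation of the kinetic lithium enolate at C8, the only enolisable position, with the activated formate should give the 2-formyl ketone as its hydrogen-bonded Z-enol; β-loss of the C12 silanolate is disfavoured because it would lead to an antiaromatic cyclopentadienone, and C12 is untouched (its descriptor changes only because C8 gains priority).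

Step 6
Reactants: 13 (4R,5Z)-2-chloro-5-(hydroxymethylidene)-4-[(2Z)-oct-2-en-1-yl]-4-[(triethylsilyl)oxy]cyclopent-2-en-1-one
Product: 14 (Z)-{(2R)-4-chloro-2-[(2Z)-oct-2-en-1-yl]-5-oxo-2-[(triethylsilyl)oxy]cyclopent-3-en-1-ylidene}methyl trifluoromethanesulfonate
Conditions: LiN(SiMe3)2, THF, −78 °C; then Comins' reagent, −78 → 0 °C; aq. NH4Cl
Reagents that add atoms: N-(5-chloropyridin-2-yl)bis(trifluoromethanesulfonyl)imide (Comins' reagent), O=S(=O)(N(c1ccc(Cl)cn1)S(=O)(=O)C(F)(F)F)C(F)(F)F
Why: O-sulfonylation of the lithium-chelated (U-shaped) enolate of the 2-formyl ketone (stereoselective enol triflate formation of a 1,3-dicarbonyl compound) should place the triflate on the formyl oxygen cis to the C9 carbonyl, giving the (Z)-enol triflate that encodes the 7Z geometry.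

Step 7
Reactants: 15 methyl hex-5-ynoate
Product: 16 methyl (5E)-6-(4,4,5,5-tetramethyl-1,3,2-dioxaborolan-2-yl)hex-5-enoate
Conditions: pinacolborane, Cp2Zr(H)Cl (10 mol %), Et3N (10 mol %), neat, 60 °C
Reagents that add atoms: pinacolborane, CC1(C)OBOC1(C)C
Why: Zirconocene-hydride-catalysed syn-hydroboration of the terminal alkyne should put boron on the terminal carbon and give only the (E)-alkenylboronate, which encodes 5E; the ester is tolerated.

Step 8
Reactants: 14 (Z)-{(2R)-4-chloro-2-[(2Z)-oct-2-en-1-yl]-5-oxo-2-[(triethylsilyl)oxy]cyclopent-3-en-1-ylidene}methyl trifluoromethanesulfonate; 16 methyl (5E)-6-(4,4,5,5-tetramethyl-1,3,2-dioxaborolan-2-yl)hex-5-enoate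
Product: 17 methyl (5E,7Z)-7-{(2R)-4-chloro-2-[(2Z)-oct-2-en-1-yl]-5-oxo-2-[(triethylsilyl)oxy]cyclopent-3-en-1-ylidene}hept-5-enoate
Conditions: Pd(PPh3)4 (5 mol %), K3PO4, 1,4-dioxane/H2O, rt → 40 °C, dark
Reagents that add atoms: none
Why: Suzuki–Miyaura coupling of the vinylogous acyl triflate with the alkenylboronate should form C6–C7 with retention at both sp2 carbons (7Z and 5E carried over), oxidative addition to the triflate being much faster than to the C10–Cl bond with PPh3 as ligand, and the mild phosphate base sparing the ester and the silyl ether.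

Step 9
Reactants: 17 methyl (5E,7Z)-7-{(2R)-4-chloro-2-[(2Z)-oct-2-en-1-yl]-5-oxo-2-[(triethylsilyl)oxy]cyclopent-3-en-1-ylidene}hept-5-enoate
Product: 18 methyl (5E,7Z)-7-{(2R)-4-chloro-2-hydroxy-2-[(2Z)-oct-2-en-1-yl]-5-oxocyclopent-3-en-1-ylidene}hept-5-enoate (the target)
Conditions: HF·pyridine, pyridine, THF, 0 °C, dark
Reagents that add atoms: none
Why: Fluoride-mediated cleavage of the tertiary triethylsilyl ether under buffered conditions (silyl ether deprotection) should free the C12 hydroxyl without ionising the doubly allylic C12–O bond or touching the cross-conjugated chlorodienone, the alkenes and the methyl ester; all stereo-elements are unchanged.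

Compound list
1 | (3Z)-non-3-en-1-ol | CCCCC/C=C\CCO | starting material
2 | (3Z)-non-3-enoic acid | CCCCC/C=C\CC(=O)O | intermediate
3 | Meldrum's acid (2,2-dimethyl-1,3-dioxane-4,6-dione) | CC1(C)OC(=O)CC(=O)O1 | starting material
4 | morpholine | C1COCCN1 | starting material
5 | 5-[(3Z)-1-hydroxynon-3-en-1-ylidene]-2,2-dimethyl-1,3-dioxane-4,6-dione (acyl Meldrum's acid) | CCCCC/C=C\CC(O)=C1C(=O)OC(C)(C)OC1=O | intermediate
6 | (5Z)-1-(morpholin-4-yl)undec-5-ene-1,3-dione | CCCCC/C=C\CC(=O)CC(=O)N1CCOCC1 | intermediate
7 | (2Z,5Z)-1-(morpholin-4-yl)-3-[(triethylsilyl)oxy]undeca-2,5-dien-1-one | CCCCC/C=C\C/C(O[Si](CC)(CC)CC)=C/C(=O)N1CCOCC1 | intermediate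
8 | vinyl chloride (chloroethene) | C=CCl | starting material
9 | 1-chlorovinyllithium | [Li]C(Cl)=C | intermediate
10 | lithium (4Z,7Z)-2-chloro-3-(morpholin-4-yl)-5-[(triethylsilyl)oxy]trideca-1,4,7-trien-3-olate (racemic at C3) | [Li+].[O-]C(N1CCOCC1)(C(Cl)=C)/C=C(O[Si](CC)(CC)CC)/C/C=C\CCCCC | intermediate
11 | (4Z,7Z)-2-chloro-5-[(triethylsilyl)oxy]trideca-1,4,7-trien-3-one | C=C(Cl)C(=O)/C=C(O[Si](CC)(CC)CC)/C/C=C\CCCCC | intermediate
12 | (4S)-2-chloro-4-[(2Z)-oct-2-en-1-yl]-4-[(triethylsilyl)oxy]cyclopent-2-en-1-one | CCCCC/C=C\C[C@@]1(O[Si](CC)(CC)CC)C=C(Cl)C(=O)C1 | intermediate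
13 | (4R,5Z)-2-chloro-5-(hydroxymethylidene)-4-[(2Z)-oct-2-en-1-yl]-4-[(triethylsilyl)oxy]cyclopent-2-en-1-one | CCCCC/C=C\C[C@@]1(O[Si](CC)(CC)CC)C=C(Cl)C(=O)/C1=C\O | intermediate
14 | (Z)-{(2R)-4-chloro-2-[(2Z)-oct-2-en-1-yl]-5-oxo-2-[(triethylsilyl)oxy]cyclopent-3-en-1-ylidene}methyl trifluoromethanesulfonate | CCCCC/C=C\C[C@@]1(O[Si](CC)(CC)CC)C=C(Cl)C(=O)/C1=C\OS(=O)(=O)C(F)(F)F | intermediate
15 | methyl hex-5-ynoate | COC(=O)CCCC#C | starting material
16 | methyl (5E)-6-(4,4,5,5-tetramethyl-1,3,2-dioxaborolan-2-yl)hex-5-enoate | COC(=O)CCC/C=C/B1OC(C)(C)C(C)(C)O1 | intermediate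
17 | methyl (5E,7Z)-7-{(2R)-4-chloro-2-[(2Z)-oct-2-en-1-yl]-5-oxo-2-[(triethylsilyl)oxy]cyclopent-3-en-1-ylidene}hept-5-enoate | CCCCC/C=C\C[C@@]1(O[Si](CC)(CC)CC)C=C(Cl)C(=O)/C1=C\C=C\CCCC(=O)OC | intermediate
18 | methyl (5E,7Z)-7-{(2R)-4-chloro-2-hydroxy-2-[(2Z)-oct-2-en-1-yl]-5-oxocyclopent-3-en-1-ylidene}hept-5-enoate, i.e. methyl (5E,7Z,12R,14Z)-10-chloro-12-hydroxy-9-oxoprosta-5,7,10,14-tetraenoate | CCCCC/C=C\C[C@@]1(O)C=C(Cl)C(=O)/C1=C\C=C\CCCC(=O)OC | target

Total steps: 9. Longest linear sequence: 8 steps (steps 1, 2, 3, 4, 5, 6, 8, 9).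

Steps most likely to fail

1. Step 4 (Proposed new method). What may go wrong: the lithiated chloroalkene may decompose, or may deprotonate C13, before the deactivated amide carbonyl is attacked. The silyl group may also be transferred from the cation before the ring closes, after which the freed 1,3-diketone closes through oxygen onto C11. Finally, the ion pair may discriminate the two senses of conrotation poorly. Fallback (known reactions; the ring is closed by olefin metathesis between C10 and C11 instead of by electrocyclisation, and the enantiomers are separated): it sets out from 2 and returns at 12. Amide coupling of 2 with N,O-dimethylhydroxylamine gives (3Z)-N-methoxy-N-methylnon-3-enamide F1. CH2=CHMgBr converts it into the vinyl ketone (5Z)-undeca-1,5-dien-3-one F2. Reformatsky addition of the zinc enolate from 4-(bromoacetyl)morpholine to the ketone carbonyl gives racemic (5Z)-3-ethenyl-3-hydroxy-1-(morpholin-4-yl)undec-5-en-1-one F3. Silylation (Et3SiOTf, 2,6-lutidine) gives racemic (5Z)-3-ethenyl-1-(morpholin-4-yl)-3-[(triethylsilyl)oxy]undec-5-en-1-one F4. Compound 9 (from 8) adds once to the morpholine amide to give racemic (7Z)-2-chloro-5-ethenyl-5-[(triethylsilyl)oxy]trideca-1,7-dien-3-one F5. Ring-closing metathesis with the second-generation Hoveyda–Grubbs catalyst gives racemic 2-chloro-4-[(2Z)-oct-2-en-1-yl]-4-[(triethylsilyl)oxy]cyclopent-2-en-1-one F6, and preparative chromatography on a chiral stationary phase gives 12.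

2. Step 6. What may go wrong: loss of enol geometry, either by sulfonylation of a non-chelated (W-shaped) enolate or by later addition–elimination of triflate, which would lead into the 7E series. Fallback (aldol condensation with isomer separation in place of the triflate and coupling): it sets out from 12 and returns at 17. The lithium enolate of 12 (LiN(iPr)2, THF, −78 °C) adds to methyl (5E)-7-oxohept-5-enoate F7, itself made from methyl hex-5-enoate and crotonaldehyde by cross-metathesis with the second-generation Hoveyda–Grubbs catalyst. This gives methyl (5E)-7-{(2S)-4-chloro-2-[(2Z)-oct-2-en-1-yl]-5-oxo-2-[(triethylsilyl)oxy]cyclopent-3-en-1-yl}-7-hydroxyhept-5-enoate F8 as a mixture of diastereomers. Mesylation and elimination (MsCl, Et3N; then DBU) should give 17 together with methyl (5E,7E)-7-{(2R)-4-chloro-2-[(2Z)-oct-2-en-1-yl]-5-oxo-2-[(triethylsilyl)oxy]cyclopent-3-en-1-ylidene}hept-5-enoate F9. The isomers are separated by chromatography, and F9 is returned to the mixture by iodine-catalysed equilibration in light.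

3. Step 5. What may go wrong: β-elimination of triethylsilanolate from the C8 enolate (to a cyclopentadienone that polymerises), or O-formylation and proton transfer during the Claisen step. Fallback (base-free aminomethylenation in place of enolate acylation): it sets out from 12 and returns at 13. Condensation of 12 with tert-butoxybis(dimethylamino)methane in toluene at 60 °C gives the enaminone (4R,5E)-2-chloro-5-[(dimethylamino)methylidene]-4-[(2Z)-oct-2-en-1-yl]-4-[(triethylsilyl)oxy]cyclopent-2-en-1-one F10, which mild aqueous acid (AcOH, THF/H2O) hydrolyses to 13.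

Further compounds
F1 | step 4 | (3Z)-N-methoxy-N-methylnon-3-enamide | CCCCC/C=C\CC(=O)N(C)OC
F2 | step 4 | (5Z)-undeca-1,5-dien-3-one | C=CC(=O)C/C=C\CCCCC
F3 | step 4 | racemic (5Z)-3-ethenyl-3-hydroxy-1-(morpholin-4-yl)undec-5-en-1-one | C=CC(O)(C/C=C\CCCCC)CC(=O)N1CCOCC1
F4 | step 4 | racemic (5Z)-3-ethenyl-1-(morpholin-4-yl)-3-[(triethylsilyl)oxy]undec-5-en-1-one | C=CC(O[Si](CC)(CC)CC)(C/C=C\CCCCC)CC(=O)N1CCOCC1
F5 | step 4 | racemic (7Z)-2-chloro-5-ethenyl-5-[(triethylsilyl)oxy]trideca-1,7-dien-3-one | C=C(Cl)C(=O)CC(C=C)(O[Si](CC)(CC)CC)C/C=C\CCCCC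
F6 | step 4 | racemic 2-chloro-4-[(2Z)-oct-2-en-1-yl]-4-[(triethylsilyl)oxy]cyclopent-2-en-1-one | CCCCC/C=C\CC1(O[Si](CC)(CC)CC)C=C(Cl)C(=O)C1
F7 | step 6 | methyl (5E)-7-oxohept-5-enoate | COC(=O)CCC/C=C/C=O
F8 | step 6 | methyl (5E)-7-{(2S)-4-chloro-2-[(2Z)-oct-2-en-1-yl]-5-oxo-2-[(triethylsilyl)oxy]cyclopent-3-en-1-yl}-7-hydroxyhept-5-enoate (mixture at C7 and C8) | CCCCC/C=C\C[C@@]1(O[Si](CC)(CC)CC)C=C(Cl)C(=O)C1C(O)/C=C/CCCC(=O)OC
F9 | step 6 | methyl (5E,7E)-7-{(2R)-4-chloro-2-[(2Z)-oct-2-en-1-yl]-5-oxo-2-[(triethylsilyl)oxy]cyclopent-3-en-1-ylidene}hept-5-enoate | CCCCC/C=C\C[C@@]1(O[Si](CC)(CC)CC)C=C(Cl)C(=O)/C1=C/C=C/CCCC(=O)OC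
F10 | step 5 | (4R,5E)-2-chloro-5-[(dimethylamino)methylidene]-4-[(2Z)-oct-2-en-1-yl]-4-[(triethylsilyl)oxy]cyclopent-2-en-1-one | CCCCC/C=C\C[C@@]1(O[Si](CC)(CC)CC)C=C(Cl)C(=O)/C1=C/N(C)C
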